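**Plan**
1. Retrosynthesis: the three silyl ethers come off last. Ring C is cut at O1–C2 and C4–C4a, giving phloroglucinol (ring A) and an α-silyloxy β-keto ester. The C2–C3 bond is cut next, a Claisen union of a benzoate with a protected glycolate.
2. Ring B of the benzoate is cut at C1'–C2' and C5'–C6'. The adjacent C3'/C4' catechol oxygens are the carbonyl oxygens of an open-chain 2,3-dione, so C2'–C5' form a bis(silyl enol ether) diene with C2' already carrying the prenyl CH2. C1' and C6' come from methyl propiolate, whose ester carbon becomes C2.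
3. Forward: prenylation of a biacetyl mono-ketal, ketal hydrolysis, double enol silylation, ring B by [4+2] cycloaddition and dehydrogenation, Claisen extension, ring C annulated onto phloroglucinol, desilylation.
4. Stereochemistry: the target has no stereocentre. The prenyl alkene is carried intact from prenyl bromide. The only geometry to control is the 3Z enol ether of the diene (thermodynamic silylation), which the s-cis conformer requires.

Key step: step 4

Abbreviations: TBS = tert-butyldimethylsilyl; MOM = methoxymethyl; DDQ = 2,3-dichloro-5,6-dicyano-1,4-benzoquinone.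

Assumption: silyl groups lost or shifted between oxygens during the hot annulation (step 7) are tolerated, because step 8 removes every silyl group and all such forms converge on the target.

**Step 1**
Reactants: 1 3,3-dimethoxybutan-2-one; 2 1-bromo-3-methylbut-2-ene (prenyl bromide)
Product: 4 2,2-dimethoxy-7-methyloct-6-en-3-one, via lithium enolate 3 (not isolated)
Conditions: LiN(iPr)2 (1.05 equiv), THF, −78 °C; then 2, −78 → 0 °C
Reagents that add atoms: none
Why: Enolate alkylation: the ketal carbon has no α-hydrogen, so deprotonation can occur only at the acetyl methyl group, and enolate 3 should be C-alkylated by the reactive primary allylic bromide in an SN2 reaction; no stereocentre is formed.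

**Step 2**
Reactants: 4 2,2-dimethoxy-7-methyloct-6-en-3-one
Product: 5 7-methyloct-6-ene-2,3-dione
Conditions: 2 M aq HCl, THF, rt
Reagents that add atoms: water, O
Why: Acid-catalysed ketal hydrolysis through the oxocarbenium ion should unmask the second carbonyl, and dilute acid at room temperature is not expected to hydrate the trisubstituted alkene; no stereocentre is formed.

**Step 3**
Reactants: 5 7-methyloct-6-ene-2,3-dione
Product: 6 (3Z)-2,3-bis(tert-butyldimethylsilyloxy)-7-methylocta-1,3,6-triene
Conditions: TBSOTf (2.4 equiv), Et3N (3 equiv), CH2Cl2, 0 °C → rt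
Reagents that add atoms: tert-butyldimethylsilyl trifluoromethanesulfonate (TBSOTf), CC(C)(C)[Si](C)(C)OS(=O)(=O)C(F)(F)F
Why: Soft enolisation with silyl triflate and amine turns each carbonyl into its silyl enol ether, each carbonyl having only one enolisable side (C1 and C4), and the equilibrating conditions should favour the 3Z isomer with the chain cis to oxygen and trans to the diene backbone; no stereocentre, only this alkene geometry.

**Step 4**
Reactants: 6 (3Z)-2,3-bis(tert-butyldimethylsilyloxy)-7-methylocta-1,3,6-triene; 7 methyl propiolate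
Product: 9 methyl 3,4-bis(tert-butyldimethylsilyloxy)-2-(3-methylbut-2-enyl)benzoate, via cyclohexadiene cycloadduct 8 (not isolated)
Conditions: 7 (3 equiv), toluene, BHT (trace), 110 °C, sealed tube; then DDQ (1.1 equiv), 0 °C → rt
Reagents that add atoms: none
Why: The electron-rich diene 6 and the electron-poor alkyne 7 should combine in a thermal, concerted but asynchronous [4+2] cycloaddition of normal electron demand, the closest known reaction type being the Diels–Alder reaction of 2,3-bis(silyloxy)buta-1,3-dienes with acetylenic esters followed by dehydrogenation to catechol ethers. Ring B closes intermolecularly by cycloaddition, the C1'–C2' and C5'–C6' bonds forming on one face of the s-cis diene to give the 1,4-cyclohexadiene 8. DDQ then abstracts hydride from the doubly allylic C5' methylene and loss of the C2' proton aromatises the ring, so the single sp3 stereocentre of 8 (C2', formed racemic) is erased and no stereocontrol is needed. The selectivity required is regiochemical: the two silyloxy groups oppose each other electronically, so the alkyl substituent at C4 of the diene decides, as in piperylene, making the CH2 terminus (C1) the more nucleophilic end, which bonds to the β-carbon of 7 and places the ester-bearing carbon next to the prenyl-bearing carbon. The 3Z geometry keeps the prenyl chain on the outside of the diene so the s-cis conformer is reachable, and the robust TBS ethers keep the catechol masked from the quinone oxidant.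

**Step 5**
Reactants: 10 tert-butyl 2-hydroxyacetate
Product: 11 tert-butyl 2-(tert-butyldimethylsilyloxy)acetate
Conditions: TBSCl, imidazole, CH2Cl2, rt
Reagents that add atoms: tert-butyldimethylsilyl chloride (TBSCl), CC(C)(C)[Si](C)(C)Cl
Why: Imidazole-promoted silylation of an unhindered primary alcohol is routine and gives a glycolate whose tert-butyl ester resists self-condensation in the next step.

**Step 6**
Reactants: 9 methyl 3,4-bis(tert-butyldimethylsilyloxy)-2-(3-methylbut-2-enyl)benzoate; 11 tert-butyl 2-(tert-butyldimethylsilyloxy)acetate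
Product: 13 tert-butyl 3-[3,4-bis(tert-butyldimethylsilyloxy)-2-(3-methylbut-2-enyl)phenyl]-2-(tert-butyldimethylsilyloxy)-3-oxopropanoate, via lithium ester enolate 12 (not isolated)
Conditions: 11 (2.5 equiv), LiN(iPr)2 (2.4 equiv), THF, −78 °C; then 9, −78 → −20 °C; AcOH quench at −78 °C
Reagents that add atoms: none
Why: Crossed Claisen condensation: the non-enolisable benzoate 9 is the only acyl acceptor, the slight deficit of amide base leaves no free strong base, and deprotonation of the β-keto ester product by the second equivalent of enolate 12 drives the acyl substitution; the new C2 stereocentre forms racemic and disappears in step 7.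

**Step 7**
Reactants: 13 tert-butyl 3-[3,4-bis(tert-butyldimethylsilyloxy)-2-(3-methylbut-2-enyl)phenyl]-2-(tert-butyldimethylsilyloxy)-3-oxopropanoate; 14 phloroglucinol
Product: 17 2-[3,4-bis(tert-butyldimethylsilyloxy)-2-(3-methylbut-2-enyl)phenyl]-3-(tert-butyldimethylsilyloxy)-5,7-dihydroxy-4H-chromen-4-one, via acylketene 15 (not isolated), via aryl diketone 16 (not isolated)
Conditions: 14 (2 equiv, anhydrous), neat melt, argon, microwave, 150 °C then 220–230 °C (minutes)
Reagents that add atoms: none
Why: Thermal Mentzer-type pyrone annulation of a β-keto ester with phloroglucinol: loss of tert-butanol should give acylketene 15, which C-acylates the strongly nucleophilic triol to give diketone 16, and 6-exo-trig attack of an ortho hydroxyl on the aryl ketone with loss of water closes ring C as the chromone; the symmetry of phloroglucinol removes any regiochemical question and no stereocentre remains.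

**Step 8**
Reactants: 17 2-[3,4-bis(tert-butyldimethylsilyloxy)-2-(3-methylbut-2-enyl)phenyl]-3-(tert-butyldimethylsilyloxy)-5,7-dihydroxy-4H-chromen-4-one
Product: 18 2-[3,4-dihydroxy-2-(3-methylbut-2-enyl)phenyl]-3,5,7-trihydroxy-4H-chromen-4-one (CNP0210655.0)
Conditions: Bu4NF (4 equiv), AcOH (4 equiv), THF, 0 °C → rt, argon
Reagents that add atoms: none
Why: Fluoride-induced desilylation, driven by Si–F bond formation, should cleave the two aryl silyl ethers and the enol-type 3-O-silyl ether, while the acetic acid buffer and exclusion of air protect the oxidation-prone catechol flavonol and the prenyl alkene is inert to fluoride.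

**Compound list**
1 | 3,3-dimethoxybutan-2-one | CC(=O)C(C)(OC)OC | starting material
2 | 1-bromo-3-methylbut-2-ene (prenyl bromide) | CC(C)=CCBr | starting material
3 | lithium 3,3-dimethoxybut-1-en-2-olate | [Li+].[O-]C(=C)C(C)(OC)OC | intermediate
4 | 2,2-dimethoxy-7-methyloct-6-en-3-one | CC(C)=CCCC(=O)C(C)(OC)OC | intermediate
5 | 7-methyloct-6-ene-2,3-dione | CC(C)=CCCC(=O)C(C)=O | intermediate
6 | (3Z)-2,3-bis(tert-butyldimethylsilyloxy)-7-methylocta-1,3,6-triene | C=C(O[Si](C)(C)C(C)(C)C)/C(O[Si](C)(C)C(C)(C)C)=C/CC=C(C)C | intermediate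
7 | methyl propiolate | C#CC(=O)OC | starting material
8 | methyl 4,5-bis(tert-butyldimethylsilyloxy)-6-(3-methylbut-2-enyl)cyclohexa-1,4-diene-1-carboxylate (racemic) | COC(=O)C1=CCC(O[Si](C)(C)C(C)(C)C)=C(O[Si](C)(C)C(C)(C)C)C1CC=C(C)C | intermediate
9 | methyl 3,4-bis(tert-butyldimethylsilyloxy)-2-(3-methylbut-2-enyl)benzoate | COC(=O)c1ccc(O[Si](C)(C)C(C)(C)C)c(O[Si](C)(C)C(C)(C)C)c1CC=C(C)C | intermediate
10 | tert-butyl 2-hydroxyacetate | CC(C)(C)OC(=O)CO | starting material
11 | tert-butyl 2-(tert-butyldimethylsilyloxy)acetate | CC(C)(C)OC(=O)CO[Si](C)(C)C(C)(C)C | intermediate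
12 | lithium 1-tert-butoxy-2-(tert-butyldimethylsilyloxy)ethen-1-olate (enolate geometry immaterial) | [Li+].[O-]C(OC(C)(C)C)=CO[Si](C)(C)C(C)(C)C | intermediate
13 | tert-butyl 3-[3,4-bis(tert-butyldimethylsilyloxy)-2-(3-methylbut-2-enyl)phenyl]-2-(tert-butyldimethylsilyloxy)-3-oxopropanoate (racemic) | CC(C)(C)OC(=O)C(O[Si](C)(C)C(C)(C)C)C(=O)c1ccc(O[Si](C)(C)C(C)(C)C)c(O[Si](C)(C)C(C)(C)C)c1CC=C(C)C | intermediate
14 | phloroglucinol (benzene-1,3,5-triol) | Oc1cc(O)cc(O)c1 | starting material
15 | 3-[3,4-bis(tert-butyldimethylsilyloxy)-2-(3-methylbut-2-enyl)phenyl]-2-(tert-butyldimethylsilyloxy)prop-1-ene-1,3-dione (acylketene) | O=C=C(O[Si](C)(C)C(C)(C)C)C(=O)c1ccc(O[Si](C)(C)C(C)(C)C)c(O[Si](C)(C)C(C)(C)C)c1CC=C(C)C | intermediate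
16 | 1-[3,4-bis(tert-butyldimethylsilyloxy)-2-(3-methylbut-2-enyl)phenyl]-2-(tert-butyldimethylsilyloxy)-3-(2,4,6-trihydroxyphenyl)propane-1,3-dione (racemic) | CC(C)=CCc1c(C(=O)C(O[Si](C)(C)C(C)(C)C)C(=O)c2c(O)cc(O)cc2O)ccc(O[Si](C)(C)C(C)(C)C)c1O[Si](C)(C)C(C)(C)C | intermediate
17 | 2-[3,4-bis(tert-butyldimethylsilyloxy)-2-(3-methylbut-2-enyl)phenyl]-3-(tert-butyldimethylsilyloxy)-5,7-dihydroxy-4H-chromen-4-one | CC(C)=CCc1c(-c2oc3cc(O)cc(O)c3c(=O)c2O[Si](C)(C)C(C)(C)C)ccc(O[Si](C)(C)C(C)(C)C)c1O[Si](C)(C)C(C)(C)C | intermediate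
18 | 2-[3,4-dihydroxy-2-(3-methylbut-2-enyl)phenyl]-3,5,7-trihydroxy-4H-chromen-4-one | CC(C)=CCc1c(-c2oc3cc(O)cc(O)c3c(=O)c2O)ccc(O)c1O | target

**Step count**
Total: 8 steps. Longest linear sequence: 7 steps (steps 1, 2, 3, 4, 6, 7, 8); step 5 is a one-step side branch.

**Steps most likely to fail**

Step 7 (thermal annulation). The melt may divert material in three ways: acylation of phloroglucinol on oxygen without the shift to carbon, pyrolysis of the tert-butyl ester followed by decarboxylation, and cyclisation of the prenyl chain onto a C3' oxygen that has lost its silyl group. The fallback builds ring C by an ionic chalcone route; it sets out from 9 and returns at 18.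
- The silyl ethers of 9 are cleaved with Bu4NF to give methyl 3,4-dihydroxy-2-(3-methylbut-2-enyl)benzoate F1.
- MOMCl and iPr2NEt convert it into methyl 3,4-bis(methoxymethoxy)-2-(3-methylbut-2-enyl)benzoate F2.
- Reduction with iBu2AlH should give [3,4-bis(methoxymethoxy)-2-(3-methylbut-2-enyl)phenyl]methanol F3, and MnO2 oxidation gives 3,4-bis(methoxymethoxy)-2-(3-methylbut-2-enyl)benzaldehyde F4.
- Claisen–Schmidt condensation of the aldehyde with commercially available 1-[2-hydroxy-4,6-bis(methoxymethoxy)phenyl]ethanone (KOH, EtOH) should give (E)-3-[3,4-bis(methoxymethoxy)-2-(3-methylbut-2-enyl)phenyl]-1-[2-hydroxy-4,6-bis(methoxymethoxy)phenyl]prop-2-en-1-one F5.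
- Algar–Flynn–Oyamada oxidation (H2O2, NaOH, MeOH) would close ring C as 2-[3,4-bis(methoxymethoxy)-2-(3-methylbut-2-enyl)phenyl]-3-hydroxy-5,7-bis(methoxymethoxy)-4H-chromen-4-one F6.
- HCl in MeOH at or slightly above room temperature removes the four MOM groups to give 18.

Step 4 (key cycloaddition). Crowding of the two TBS-oxy groups in the s-cis conformer may slow the cycloaddition enough for diene hydrolysis, propiolate oligomerisation and regiochemical leakage to compete. The fallback keeps the same two ring bonds but uses a more reactive alkene dienophile as a propiolate surrogate; it sets out from 6 and returns at 9.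
- Cycloaddition of 6 with methyl 2-chloroacrylate (toluene, 80 °C) should give methyl 1-chloro-3,4-bis(tert-butyldimethylsilyloxy)-2-(3-methylbut-2-enyl)cyclohex-3-ene-1-carboxylate F7 as a diastereomer mixture.
- DBU-mediated loss of hydrogen chloride would give cycloadduct 8 and/or its conjugated isomer methyl 3,4-bis(tert-butyldimethylsilyloxy)-2-(3-methylbut-2-enyl)cyclohexa-1,3-diene-1-carboxylate F8.
- DDQ dehydrogenates either diene to 9.

Step 6 (crossed Claisen). Acyl substitution at the hindered, electron-rich ester may be outrun by proton transfer from the benzylic and allylic prenyl CH2 (with double-bond migration) or by oxygen-to-carbon silyl shift in the enolate on warming. The fallback replaces acyl substitution by a fast aldol addition and an oxidation; it sets out from 9 and returns at 13.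
- iBu2AlH reduces 9 to [3,4-bis(tert-butyldimethylsilyloxy)-2-(3-methylbut-2-enyl)phenyl]methanol F9.
- MnO2 oxidises it to 3,4-bis(tert-butyldimethylsilyloxy)-2-(3-methylbut-2-enyl)benzaldehyde F10.
- Addition of enolate 12 at −78 °C should give tert-butyl 3-[3,4-bis(tert-butyldimethylsilyloxy)-2-(3-methylbut-2-enyl)phenyl]-2-(tert-butyldimethylsilyloxy)-3-hydroxypropanoate F11 as a diastereomer mixture.
- Dess–Martin periodinane with NaHCO3 oxidises it to 13.

**Further compounds**
F1 | step 7 | methyl 3,4-dihydroxy-2-(3-methylbut-2-enyl)benzoate | COC(=O)c1ccc(O)c(O)c1CC=C(C)C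
F2 | step 7 | methyl 3,4-bis(methoxymethoxy)-2-(3-methylbut-2-enyl)benzoate | COCOc1ccc(C(=O)OC)c(CC=C(C)C)c1OCOC
F3 | step 7 | [3,4-bis(methoxymethoxy)-2-(3-methylbut-2-enyl)phenyl]methanol | COCOc1ccc(CO)c(CC=C(C)C)c1OCOC
F4 | step 7 | 3,4-bis(methoxymethoxy)-2-(3-methylbut-2-enyl)benzaldehyde | COCOc1ccc(C=O)c(CC=C(C)C)c1OCOC
F5 | step 7 | (E)-3-[3,4-bis(methoxymethoxy)-2-(3-methylbut-2-enyl)phenyl]-1-[2-hydroxy-4,6-bis(methoxymethoxy)phenyl]prop-2-en-1-one | COCOc1cc(O)c(C(=O)/C=C/c2ccc(OCOC)c(OCOC)c2CC=C(C)C)c(OCOC)c1
F6 | step 7 | 2-[3,4-bis(methoxymethoxy)-2-(3-methylbut-2-enyl)phenyl]-3-hydroxy-5,7-bis(methoxymethoxy)-4H-chromen-4-one | COCOc1cc(OCOC)c2c(=O)c(O)c(-c3ccc(OCOC)c(OCOC)c3CC=C(C)C)oc2c1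
F7 | step 4 | methyl 1-chloro-3,4-bis(tert-butyldimethylsilyloxy)-2-(3-methylbut-2-enyl)cyclohex-3-ene-1-carboxylate (diastereomer mixture, racemic) | COC(=O)C1(Cl)CCC(O[Si](C)(C)C(C)(C)C)=C(O[Si](C)(C)C(C)(C)C)C1CC=C(C)C
F8 | step 4 | methyl 3,4-bis(tert-butyldimethylsilyloxy)-2-(3-methylbut-2-enyl)cyclohexa-1,3-diene-1-carboxylate | COC(=O)C1=C(CC=C(C)C)C(O[Si](C)(C)C(C)(C)C)=C(O[Si](C)(C)C(C)(C)C)CC1
F9 | step 6 | [3,4-bis(tert-butyldimethylsilyloxy)-2-(3-methylbut-2-enyl)phenyl]methanol | CC(C)=CCc1c(CO)ccc(O[Si](C)(C)C(C)(C)C)c1O[Si](C)(C)C(C)(C)C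
F10 | step 6 | 3,4-bis(tert-butyldimethylsilyloxy)-2-(3-methylbut-2-enyl)benzaldehyde | CC(C)=CCc1c(C=O)ccc(O[Si](C)(C)C(C)(C)C)c1O[Si](C)(C)C(C)(C)C
F11 | step 6 | tert-butyl 3-[3,4-bis(tert-butyldimethylsilyloxy)-2-(3-methylbut-2-enyl)phenyl]-2-(tert-butyldimethylsilyloxy)-3-hydroxypropanoate (diastereomer mixture, racemic) | CC(C)(C)OC(=O)C(O[Si](C)(C)C(C)(C)C)C(O)c1ccc(O[Si](C)(C)C(C)(C)C)c(O[Si](C)(C)C(C)(C)C)c1CC=C(C)C
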